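**Remark:** Fertidin is taken as the 4-methoxybenzoate of jaeschkeanadiol with the (3R,3aS,4S,8aR) configuration encoded in the SMILES; target positions are given in hydroazulene numbering (C1–C3, C3a, C4–C8, C8a).

The route rests on disconnecting the cyclopentane at C1–C8a, the bond between the unfunctionalised ring methylene and the methyl-bearing quaternary ring-fusion carbon. An acyclic (Z)-β-iodoenone carrying an isopropenyl group (C8a, its methyl and C8) undergoes Pd-catalysed 5-exo-trig carbopalladation; the resulting neopentylpalladium cannot β-eliminate and is intercepted by tributyl(vinyl)stannane. One operation thus closes the five-membered ring, creates the quaternary stereocentre C8a under control of C3a, and extends C8 to the allyl arm (C8–C7) used later to close the seven-membered ring by metathesis. C3 and C4 are then set by substrate-controlled additions.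

Key step: step 7

Step 1
Reactants: 1 (R)-4-benzyloxazolidin-2-one; 2 3-methylbut-3-enoic acid
Product: 4 (R)-4-benzyl-3-(3-methylbut-3-enoyl)oxazolidin-2-one, via mixed pivalic anhydride 3 (not isolated)
Conditions: PivCl, Et3N, THF, −20 °C; then 1, LiCl, rt
Reagents that add atoms: none
Why: N-acylation of the LiCl-activated oxazolidinone by a mixed anhydride is the standard base-free way to Evans imides and should keep the β,γ-alkene out of conjugation; no stereocentre is formed.

Step 2
Reactants: 4 (R)-4-benzyl-3-(3-methylbut-3-enoyl)oxazolidin-2-one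
Product: 5 (R)-4-benzyl-3-[(2S)-2-(hydroxymethyl)-3-methylbut-3-enoyl]oxazolidin-2-one
Conditions: TiCl4, i-Pr2NEt, CH2Cl2, 0 °C; then 1,3,5-trioxane, TiCl4, 0 °C
Reagents that add atoms: 1,3,5-trioxane C1OCOCO1
Why: In this Evans auxiliary-controlled hydroxymethylation the chelated (Z)-titanium enolate should be attacked by TiCl4-activated formaldehyde at the α-carbon on the face opposite the benzyl group, which sets the future C3a as (S).

Step 3
Reactants: 5 (R)-4-benzyl-3-[(2S)-2-(hydroxymethyl)-3-methylbut-3-enoyl]oxazolidin-2-one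
Product: 6 (2S)-2-(hydroxymethyl)-N-methoxy-N,3-dimethylbut-3-enamide
Conditions: MeNH(OMe)·HCl, AlMe3, CH2Cl2, −10 °C to rt
Reagents that add atoms: N,O-dimethylhydroxylamine hydrochloride CNOC.Cl
Why: Weinreb amide formation by aluminium amide transamination is assisted by the free β-hydroxyl, cleaves the exocyclic imide carbonyl selectively and releases the auxiliary without touching the stereocentre.

Step 4
Reactants: 6 (2S)-2-(hydroxymethyl)-N-methoxy-N,3-dimethylbut-3-enamide
Product: 7 (2S)-2-{[(tert-butyldimethylsilyl)oxy]methyl}-N-methoxy-N,3-dimethylbut-3-enamide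
Conditions: TBSCl, imidazole, DMF, rt
Reagents that add atoms: tert-butyldimethylsilyl chloride CC(C)(C)[Si](C)(C)Cl
Why: Silylation of the primary alcohol is routine and is needed because a free β-hydroxy ynone would cyclise by oxa-Michael addition in the next two steps.

Step 5
Reactants: 7 (2S)-2-{[(tert-butyldimethylsilyl)oxy]methyl}-N-methoxy-N,3-dimethylbut-3-enamide
Product: 8 (4S)-4-{[(tert-butyldimethylsilyl)oxy]methyl}-5-methylhex-5-en-1-yn-3-one
Conditions: HC≡CMgBr, THF, −78 to 0 °C; inverse quench into cold aq. NaHSO4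
Reagents that add atoms: ethynylmagnesium bromide C#C[Mg]Br
Why: In this Weinreb ketone synthesis the chelated tetrahedral intermediate should hold until the acidic quench, so the terminal ynone is released without over-addition and the α-stereocentre is not exposed to base.

Step 6
Reactants: 8 (4S)-4-{[(tert-butyldimethylsilyl)oxy]methyl}-5-methylhex-5-en-1-yn-3-one
Product: 9 (1Z,4S)-4-{[(tert-butyldimethylsilyl)oxy]methyl}-1-iodo-5-methylhexa-1,5-dien-3-one
Conditions: NaI, AcOH, rt, dark
Reagents that add atoms: sodium iodide [Na+].[I-]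
Why: Conjugate hydroiodination of an ynone with NaI in acetic acid is a kinetically controlled anti addition that should give the (Z)-β-iodoenone, the geometry the ring closure needs.

Step 7
Reactants: 9 (1Z,4S)-4-{[(tert-butyldimethylsilyl)oxy]methyl}-1-iodo-5-methylhexa-1,5-dien-3-one
Product: 11 (4S,5S)-5-{[(tert-butyldimethylsilyl)oxy]methyl}-4-methyl-4-(prop-2-en-1-yl)cyclopent-2-en-1-one, via neopentylpalladium iodide complex 10 (not isolated)
Conditions: Pd(PPh3)4 (10 mol%), Bu3SnCH=CH2 (1.5 equiv, slow addition), toluene, 80 °C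
Reagents that add atoms: tributyl(vinyl)stannane C=C[Sn](CCCC)(CCCC)CCCC
Why: Oxidative addition of zerovalent palladium to the vinyl C–I bond of 9 gives a vinylpalladium iodide whose tethered 1,1-disubstituted alkene inserts by syn carbopalladation, forming the C1–C8a bond and the quaternary centre and leaving the neopentylpalladium 10, which has no β-hydrogen and is therefore transmetalated by the vinylstannane and reductively eliminated to the allyl group. The closest known reaction type is the intramolecular Heck cyclisation with anion capture by an organostannane (domino Heck–Stille). The cyclopentenone ring closes in the 5-exo-trig mode. C8a is controlled by the existing C3a stereocentre: in the four-centre insertion transition state the alkene plane is perpendicular to the forming ring, so the palladium-bearing CH2 should eclipse the C3a hydrogen and not the silyloxymethyl group, which puts the future allyl arm trans and the methyl cis to that group. The step needs ring closure to outrun direct Stille coupling of the vinyl iodide, which the intramolecular 5-exo insertion and slow addition of the stannane should secure, and exo over endo insertion, which syn carbopalladation of a 1,1-disubstituted alkene favours strongly.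

Step 8
Reactants: 11 (4S,5S)-5-{[(tert-butyldimethylsilyl)oxy]methyl}-4-methyl-4-(prop-2-en-1-yl)cyclopent-2-en-1-one
Product: 12 (2S,3R)-2-{[(tert-butyldimethylsilyl)oxy]methyl}-3-methyl-3-(prop-2-en-1-yl)cyclopentan-1-one
Conditions: Cu(OAc)2 (5 mol%), 1,2-bis(diphenylphosphino)benzene (5 mol%), (EtO)2MeSiH, t-BuOH, toluene, rt
Reagents that add atoms: none
Why: Copper hydride conjugate reduction is chemoselective for the enone over the isolated allyl alkene, and the copper enolate is protonated at C2, so C3a is not touched.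

Step 9
Reactants: 12 (2S,3R)-2-{[(tert-butyldimethylsilyl)oxy]methyl}-3-methyl-3-(prop-2-en-1-yl)cyclopentan-1-one
Product: 13 (1R,2S,3R)-2-{[(tert-butyldimethylsilyl)oxy]methyl}-3-methyl-1-(propan-2-yl)-3-(prop-2-en-1-yl)cyclopentan-1-ol
Conditions: i-PrMgCl, CeCl3, THF, −78 to 0 °C
Reagents that add atoms: isopropylmagnesium chloride CC(C)[Mg]Cl
Why: Organocerium 1,2-addition should suppress enolisation and β-hydride reduction of the hindered ketone, and the isopropyl group should enter anti to the adjacent silyloxymethyl substituent, setting C3 with the hydroxyl cis to that substituent and to the C8a methyl.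

Step 10
Reactants: 13 (1R,2S,3R)-2-{[(tert-butyldimethylsilyl)oxy]methyl}-3-methyl-1-(propan-2-yl)-3-(prop-2-en-1-yl)cyclopentan-1-ol
Product: 14 (1R,2S,3R)-2-(hydroxymethyl)-3-methyl-1-(propan-2-yl)-3-(prop-2-en-1-yl)cyclopentan-1-ol
Conditions: TBAF, THF, 0 °C to rt
Reagents that add atoms: none
Why: Fluoride-mediated cleavage of the primary silyl ether is routine and leaves the tertiary alcohol, the alkene and all stereocentres unchanged.

Step 11
Reactants: 14 (1R,2S,3R)-2-(hydroxymethyl)-3-methyl-1-(propan-2-yl)-3-(prop-2-en-1-yl)cyclopentan-1-ol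
Product: 15 (1R,2R,5R)-2-hydroxy-5-methyl-2-(propan-2-yl)-5-(prop-2-en-1-yl)cyclopentane-1-carbaldehyde
Conditions: TEMPO (10 mol%), PhI(OAc)2, CH2Cl2, rt
Reagents that add atoms: none
Why: The TEMPO/PhI(OAc)2 oxidation acts only on the primary alcohol and is neutral enough to avoid retro-aldol cleavage or epimerisation of the β-hydroxy aldehyde.

Step 12
Reactants: 15 (1R,2R,5R)-2-hydroxy-5-methyl-2-(propan-2-yl)-5-(prop-2-en-1-yl)cyclopentane-1-carbaldehyde
Product: 16 (1R,2S,3R)-2-[(1S)-1-hydroxy-3-methylbut-3-en-1-yl]-3-methyl-1-(propan-2-yl)-3-(prop-2-en-1-yl)cyclopentan-1-ol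
Conditions: 2-methylallylmagnesium chloride (3 equiv), THF, −78 °C
Reagents that add atoms: 2-methylallylmagnesium chloride CC(=C)C[Mg]Cl
Why: In this chelation-controlled Grignard addition (Cram chelate) the magnesium alkoxide of the tertiary hydroxyl should bind the aldehyde oxygen, and the nucleophile should add on the side of the C3a hydrogen, away from the quaternary C8a, which sets C4 as (S) (anti 1,3-diol).

Step 13
Reactants: 16 (1R,2S,3R)-2-[(1S)-1-hydroxy-3-methylbut-3-en-1-yl]-3-methyl-1-(propan-2-yl)-3-(prop-2-en-1-yl)cyclopentan-1-ol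
Product: 17 (3R,3aS,4S,8aR)-6,8a-dimethyl-3-(propan-2-yl)-1,2,3,3a,4,5,8,8a-octahydroazulene-3,4-diol (jaeschkeanadiol)
Conditions: second-generation Grubbs catalyst RuCl2(=CHPh)(PCy3)(H2IMes) (5 mol%), CH2Cl2 (0.005 M), 40 °C
Reagents that add atoms: none
Why: Ring-closing metathesis of the allyl and 2-methylallyl groups should give the trisubstituted C6=C7 alkene in a seven-membered ring, and the trans arrangement of the two arms on the cyclopentane becomes the trans ring fusion.

Step 14
Reactants: 17 (3R,3aS,4S,8aR)-6,8a-dimethyl-3-(propan-2-yl)-1,2,3,3a,4,5,8,8a-octahydroazulene-3,4-diol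
Product: 18 (3R,3aS,4S,8aR)-3-hydroxy-6,8a-dimethyl-3-(propan-2-yl)-1,2,3,3a,4,5,8,8a-octahydroazulen-4-yl 4-methoxybenzoate (Fertidin)
Conditions: 4-MeOC6H4COCl, Et3N, DMAP (cat.), CH2Cl2, 0 °C to rt
Reagents that add atoms: 4-methoxybenzoyl chloride COc1ccc(cc1)C(Cl)=O
Why: DMAP-catalysed acylation should esterify only the secondary C4 hydroxyl, because the tertiary C3 hydroxyl is too hindered to react.

**Compound list**

1 | (R)-4-benzyloxazolidin-2-one | O=C1N[C@H](Cc2ccccc2)CO1 | starting material
2 | 3-methylbut-3-enoic acid | CC(=C)CC(=O)O | starting material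
3 | 3-methylbut-3-enoic pivalic anhydride | CC(=C)CC(=O)OC(=O)C(C)(C)C | intermediate
4 | (R)-4-benzyl-3-(3-methylbut-3-enoyl)oxazolidin-2-one | CC(=C)CC(=O)N1[C@H](Cc2ccccc2)COC1=O | intermediate
5 | (R)-4-benzyl-3-[(2S)-2-(hydroxymethyl)-3-methylbut-3-enoyl]oxazolidin-2-one | CC(=C)[C@@H](CO)C(=O)N1[C@H](Cc2ccccc2)COC1=O | intermediate
6 | (2S)-2-(hydroxymethyl)-N-methoxy-N,3-dimethylbut-3-enamide | CC(=C)[C@@H](CO)C(=O)N(C)OC | intermediate
7 | (2S)-2-{[(tert-butyldimethylsilyl)oxy]methyl}-N-methoxy-N,3-dimethylbut-3-enamide | CC(=C)[C@@H](CO[Si](C)(C)C(C)(C)C)C(=O)N(C)OC | intermediate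
8 | (4S)-4-{[(tert-butyldimethylsilyl)oxy]methyl}-5-methylhex-5-en-1-yn-3-one | CC(=C)[C@@H](CO[Si](C)(C)C(C)(C)C)C(=O)C#C | intermediate
9 | (1Z,4S)-4-{[(tert-butyldimethylsilyl)oxy]methyl}-1-iodo-5-methylhexa-1,5-dien-3-one | CC(=C)[C@@H](CO[Si](C)(C)C(C)(C)C)C(=O)/C=C\I | intermediate
10 | iodo{[5-{[(tert-butyldimethylsilyl)oxy]methyl}-1-methyl-4-oxocyclopent-2-en-1-yl]methyl}bis(triphenylphosphine)palladium, ring configuration as in 11 | O=C1C=C[C@](C)(C[Pd-2](I)([P+](c2ccccc2)(c2ccccc2)c2ccccc2)[P+](c2ccccc2)(c2ccccc2)c2ccccc2)[C@H]1CO[Si](C)(C)C(C)(C)C | intermediate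
11 | (4S,5S)-5-{[(tert-butyldimethylsilyl)oxy]methyl}-4-methyl-4-(prop-2-en-1-yl)cyclopent-2-en-1-one | O=C1C=C[C@](C)(CC=C)[C@H]1CO[Si](C)(C)C(C)(C)C | intermediate
12 | (2S,3R)-2-{[(tert-butyldimethylsilyl)oxy]methyl}-3-methyl-3-(prop-2-en-1-yl)cyclopentan-1-one | O=C1CC[C@](C)(CC=C)[C@H]1CO[Si](C)(C)C(C)(C)C | intermediate
13 | (1R,2S,3R)-2-{[(tert-butyldimethylsilyl)oxy]methyl}-3-methyl-1-(propan-2-yl)-3-(prop-2-en-1-yl)cyclopentan-1-ol | CC(C)[C@]1(O)CC[C@](C)(CC=C)[C@H]1CO[Si](C)(C)C(C)(C)C | intermediate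
14 | (1R,2S,3R)-2-(hydroxymethyl)-3-methyl-1-(propan-2-yl)-3-(prop-2-en-1-yl)cyclopentan-1-ol | CC(C)[C@]1(O)CC[C@](C)(CC=C)[C@H]1CO | intermediate
15 | (1R,2R,5R)-2-hydroxy-5-methyl-2-(propan-2-yl)-5-(prop-2-en-1-yl)cyclopentane-1-carbaldehyde | CC(C)[C@]1(O)CC[C@](C)(CC=C)[C@H]1C=O | intermediate
16 | (1R,2S,3R)-2-[(1S)-1-hydroxy-3-methylbut-3-en-1-yl]-3-methyl-1-(propan-2-yl)-3-(prop-2-en-1-yl)cyclopentan-1-ol | CC(C)[C@]1(O)CC[C@](C)(CC=C)[C@H]1[C@@H](O)CC(C)=C | intermediate
17 | (3R,3aS,4S,8aR)-6,8a-dimethyl-3-(propan-2-yl)-1,2,3,3a,4,5,8,8a-octahydroazulene-3,4-diol (jaeschkeanadiol) | O[C@H]1CC(C)=CC[C@@]2(C)CC[C@@](O)(C(C)C)[C@H]12 | intermediate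
18 | (3R,3aS,4S,8aR)-3-hydroxy-6,8a-dimethyl-3-(propan-2-yl)-1,2,3,3a,4,5,8,8a-octahydroazulen-4-yl 4-methoxybenzoate (Fertidin) | COc1ccc(C(=O)O[C@H]2CC(C)=CC[C@@]3(C)CC[C@@](O)(C(C)C)[C@H]23)cc1 | target

**Step count and risks**

Total step count: 14. Longest linear sequence: 14 steps (from 1 and 2 to 18).

Step 7 (key step). The vinylpalladium may cross-couple with the stannane before it cyclises. The hindered neopentylpalladium may also be transmetalated so slowly that it adds to the enone double bond (3-exo) or decomposes, and facial selectivity at C8a may be incomplete. The fallback replaces transmetalation by the faster CO insertion and sets out from 9. Cyclisation under PdCl2(PPh3)2, CO (1 atm), MeOH and Et3N in DMF at 70 °C should give the methyl ester methyl 2-[(1S,5S)-5-{[(tert-butyldimethylsilyl)oxy]methyl}-1-methyl-4-oxocyclopent-2-en-1-yl]acetate F1. Copper hydride conjugate reduction as in step 8 should give the keto ester methyl 2-[(1R,2S)-2-{[(tert-butyldimethylsilyl)oxy]methyl}-1-methyl-3-oxocyclopentyl]acetate F2. Ketone-selective addition of i-PrMgCl/CeCl3 at −78 °C should give the hydroxy ester methyl 2-[(1R,2S,3R)-2-{[(tert-butyldimethylsilyl)oxy]methyl}-3-hydroxy-1-methyl-3-(propan-2-yl)cyclopentyl]acetate F3. DIBAL-H at −78 °C should give the aldehyde 2-[(1R,2S,3R)-2-{[(tert-butyldimethylsilyl)oxy]methyl}-3-hydroxy-1-methyl-3-(propan-2-yl)cyclopentyl]acetaldehyde F4, and Wittig methylenation (Ph3PCH3Br, KOt-Bu, THF) returns to the route at 13.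

Step 2. TiCl4-activated formaldehyde may undergo a carbonyl-ene (Prins) reaction with the 1,1-disubstituted alkene, or the alkene may move into conjugation and react at the γ-carbon. The fallback uses a Lewis-acid-free enolate alkylation and sets out from 4. The sodium enolate (NaHMDS, THF, −78 °C) is alkylated with 4-methoxybenzyl chloromethyl ether on the face opposite the benzyl group to give the ether (4R)-4-benzyl-3-[(2S)-2-{[(4-methoxyphenyl)methoxy]methyl}-3-methylbut-3-enoyl]oxazolidin-2-one F5. Oxidative removal of the 4-methoxybenzyl group (DDQ, CH2Cl2/H2O) returns to the route at 5.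

Step 12. The magnesium chelate may not form cleanly, giving poor facial selectivity at C4, or the magnesium aldolate may undergo retro-aldol cleavage.

Further compounds
F1 | step 7 | methyl 2-[(1S,5S)-5-{[(tert-butyldimethylsilyl)oxy]methyl}-1-methyl-4-oxocyclopent-2-en-1-yl]acetate | O=C1C=C[C@](C)(CC(=O)OC)[C@H]1CO[Si](C)(C)C(C)(C)C
F2 | step 7 | methyl 2-[(1R,2S)-2-{[(tert-butyldimethylsilyl)oxy]methyl}-1-methyl-3-oxocyclopentyl]acetate | O=C1CC[C@](C)(CC(=O)OC)[C@H]1CO[Si](C)(C)C(C)(C)C
F3 | step 7 | methyl 2-[(1R,2S,3R)-2-{[(tert-butyldimethylsilyl)oxy]methyl}-3-hydroxy-1-methyl-3-(propan-2-yl)cyclopentyl]acetate | CC(C)[C@]1(O)CC[C@](C)(CC(=O)OC)[C@H]1CO[Si](C)(C)C(C)(C)C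
F4 | step 7 | 2-[(1R,2S,3R)-2-{[(tert-butyldimethylsilyl)oxy]methyl}-3-hydroxy-1-methyl-3-(propan-2-yl)cyclopentyl]acetaldehyde | CC(C)[C@]1(O)CC[C@](C)(CC=O)[C@H]1CO[Si](C)(C)C(C)(C)C
F5 | step 2 | (4R)-4-benzyl-3-[(2S)-2-{[(4-methoxyphenyl)methoxy]methyl}-3-methylbut-3-enoyl]oxazolidin-2-one | CC(=C)[C@@H](COCc1ccc(OC)cc1)C(=O)N1[C@H](Cc2ccccc2)COC1=O
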